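**Strategy.** Lignan locants are used (C7, C8, C9; C7', C8', C9'; ring A = C7–O–C9'–C8'–C8, ring B = C7'–O–C9–C8–C8'). Everything rests on cutting ring B at O–C7' and C9–C8: the 1,3-relationship of benzylic C7' and quaternary C8 across C8' is read as the polarised bond of a lactone-fused donor–acceptor cyclopropane (aryl donor on C7', lactone and ester acceptors on C8). A Lewis-acid-catalysed (3+2) annulation with formaldehyde inserts the O–C9 unit into that bond in one operation, closing ring B cis-fused and, by inversion at C7', turning the exo aryl of the cyclopropane into the endo aryl of the target. Ring A is then finished from the lactone carbonyl (C7).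

Key step: step 4

Assumption (chemistry): the (S)-configured diarylprolinol silyl ether is taken to shield the iminium face as in its established enal additions, which should lead to (2S,3R)-5; were the sense opposite, the (R)-catalyst would be used with no other change.

Step 1
Reactants: 1 coniferaldehyde [(E)-3-(4-hydroxy-3-methoxyphenyl)prop-2-enal]; 2 benzyl bromide
Product: 3 (E)-3-[4-(benzyloxy)-3-methoxyphenyl]prop-2-enal
Conditions: BnBr, K2CO3, DMF, rt
Reagents that add atoms: benzyl bromide 2, BrCc1ccccc1
Why: Williamson etherification of the phenol, the only acidic site, should proceed cleanly, forms no stereocenter and keeps the aryl group electron-rich for its later donor role.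

Step 2
Reactants: 3; 4 dimethyl bromomalonate
Product: 5 dimethyl (2S,3R)-2-[4-(benzyloxy)-3-methoxyphenyl]-3-formylcyclopropane-1,1-dicarboxylate
Conditions: (S)-2-[diphenyl(trimethylsilyloxy)methyl]pyrrolidine (20 mol%), 2,6-lutidine, CH2Cl2, 0 °C to rt
Reagents that add atoms: dimethyl bromomalonate 4, COC(=O)C(Br)C(=O)OC
Why: Organocatalytic Michael-initiated ring closure, in which the bromomalonate adds to the β-carbon of the iminium ion of 3 on the face not shielded by the diphenyl(silyloxy)methyl group and the resulting enamine closes the ring by 3-exo-tet alkylation, should set C7' and C8' together with aryl and formyl trans.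

Step 3
Reactants: 5
Product: 7 methyl (1S,5R,6S)-6-[4-(benzyloxy)-3-methoxyphenyl]-2-oxo-3-oxabicyclo[3.1.0]hexane-1-carboxylate, via hydroxymethyl diester 6 (not isolated)
Conditions: NaBH4, MeOH, 0 °C to rt
Reagents that add atoms: none
Why: Chemoselective borohydride reduction of the aldehyde followed by 5-exo-trig lactonisation onto the only ester that is cis to the new CH2OH group should give the fused lactone, and this desymmetrisation of the malonate fixes C8 because the trans ester cannot reach.

Step 4
Reactants: 7; 8 formaldehyde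
Product: 9 methyl (3aR,4R,6aR)-4-[4-(benzyloxy)-3-methoxyphenyl]-1-oxotetrahydro-1H,3H-furo[3,4-c]furan-6a(6H)-carboxylate
Conditions: monomeric CH2O (excess, freshly cracked from paraformaldehyde), Sn(OTf)2 (10 mol%), 4 Å MS, CH2Cl2, −40 to 0 °C
Reagents that add atoms: formaldehyde 8, C=O
Why: Sn(OTf)2 chelates the lactone and ester carbonyls on C8 and polarises the C8–C7' bond of 7; the formaldehyde oxygen attacks C7' from the backside (SN2-like) to give an O-alkylated formaldehyde (oxocarbenium) tethered to a tin enolate, which closes by aldol-type attack of C8 on C9. The closest known reaction type is the Lewis-acid-catalysed (3+2) annulation of aryl-substituted cyclopropane-1,1-dicarbonyl compounds with aldehydes, formaldehyde being an unhindered aldehyde partner. Ring B is the only ring closed: intermolecular C–O bond formation at C7', then a 5-(enolexo)-endo-trig C–C closure onto the oxocarbenium carbon. C7' is set by inversion of the cyclopropane carbon, so the exo aryl of 7 (trans to C9') becomes the endo aryl (cis to C9') of 9; C8 is set by the ring fusion, since the enolate can bond to C9 only on the face that carries the C7' tether, which leaves the ester on the convex face; C8' is untouched. The step needs backside capture to outrun free ionisation at C7', and cleavage of C8–C7' instead of C8–C8'; chelated 1,1-diacceptor activation at low temperature should secure the first, and the aryl donor on C7' alone the second.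

Step 5
Reactants: 9
Product: 10 (3aR,4R,6aR)-4-[4-(benzyloxy)-3-methoxyphenyl]tetrahydro-1H,3H-furo[3,4-c]furan-1-one
Conditions: LiCl, H2O, DMSO, 130 °C
Reagents that add atoms: none
Why: Krapcho dealkoxycarbonylation (chloride demethylates the angular ester, the carboxylate loses CO2 and the lactone enolate is protonated) should leave C8 cis-fused, because a trans-fused bicyclo[3.3.0] lactone is prohibitively strained, and the neutral medium should spare the benzylic ether at C7'.

Step 6
Reactants: 10
Product: 11 (3aR,4R,6aS)-4-[4-(benzyloxy)-3-methoxyphenyl]-6a-hydroxytetrahydro-1H,3H-furo[3,4-c]furan-1-one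
Conditions: KN(SiMe3)2, THF, −78 °C; then 2-(phenylsulfonyl)-3-phenyloxaziridine; aq NH4Cl
Reagents that add atoms: 2-(phenylsulfonyl)-3-phenyloxaziridine, O=S(=O)(c1ccccc1)N1OC1c1ccccc1
Why: Enolate oxidation with an N-sulfonyloxaziridine should hydroxylate C8 on the convex face, the only face compatible with cis ring fusion, so that the tertiary alcohol is cis to H8', while β-elimination of the ring-B oxygen is disfavoured because the C9–O bond lies close to the enolate plane.

Step 7
Reactants: 11; 12 1-(benzyloxy)-4-bromo-2-methoxybenzene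
Product: 15 (3S,4R,5R)-5-[4-(benzyloxy)-3-methoxyphenyl]-3-{[4-(benzyloxy)-3-methoxyphenyl](hydroxy)methyl}-4-(hydroxymethyl)oxolan-3-ol (both C7 epimers), via aryllithium 13 (not isolated), via keto diol 14 (not isolated)
Conditions: 12, n-BuLi, THF, −78 °C; then 11, −78 °C; then MeOH, NaBH4, −78 to 0 °C
Reagents that add atoms: 1-(benzyloxy)-4-bromo-2-methoxybenzene 12, COc1cc(Br)ccc1OCc1ccccc1
Why: Bromine–lithium exchange gives 13, of which one equivalent deprotonates the tertiary alcohol and a second adds once to the lactone carbonyl (the lithium hemiketal is stable at low temperature), and borohydride reduction of the released aryl ketone 14 in the same flask should give the triol, whose new carbinol center C7 need not be controlled because it is ionised in step 8.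

Step 8
Reactants: 15
Product: 16 (1R,3aS,4R,6aR)-1,4-bis[4-(benzyloxy)-3-methoxyphenyl]tetrahydro-1H,3H-furo[3,4-c]furan-3a(4H)-ol
Conditions: camphorsulfonic acid (10 mol%), 4 Å MS, CH2Cl2, 0 °C
Reagents that add atoms: none
Why: Acid-catalysed cyclodehydration (SN1 etherification), in which the electron-rich benzylic alcohol at C7 ionises and the C9' hydroxyl closes ring A on the cation, should make both C7 epimers converge on the exo aryl isomer, because the endo,endo alternative would force both aryl groups into the concave face.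

Step 9
Reactants: 16
Product: 17 (1R,3aS,4R,6aR)-1,4-bis(4-hydroxy-3-methoxyphenyl)tetrahydro-1H,3H-furo[3,4-c]furan-3a(4H)-ol (the target; aryl at C7 exo, aryl at C7' endo)
Conditions: H2 (1 atm), 10% Pd/C, EtOAc, rt, stopped at full debenzylation
Reagents that add atoms: none
Why: Hydrogenolysis of the two aryl benzyl ethers over palladium should be faster than cleavage of the ring benzylic C–O bonds if the reaction is stopped at full conversion, and no stereocenter is touched.

**Compound list**

1 | coniferaldehyde, (E)-3-(4-hydroxy-3-methoxyphenyl)prop-2-enal | COc1cc(/C=C/C=O)ccc1O | starting material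
2 | benzyl bromide | BrCc1ccccc1 | starting material
3 | (E)-3-[4-(benzyloxy)-3-methoxyphenyl]prop-2-enal | COc1cc(/C=C/C=O)ccc1OCc1ccccc1 | intermediate
4 | dimethyl bromomalonate | COC(=O)C(Br)C(=O)OC | starting material
5 | dimethyl (2S,3R)-2-[4-(benzyloxy)-3-methoxyphenyl]-3-formylcyclopropane-1,1-dicarboxylate | O=C[C@@H]1[C@@H](c2ccc(OCc3ccccc3)c(OC)c2)C1(C(=O)OC)C(=O)OC | intermediate
6 | dimethyl (2S,3R)-2-[4-(benzyloxy)-3-methoxyphenyl]-3-(hydroxymethyl)cyclopropane-1,1-dicarboxylate (formed in the flask) | OC[C@@H]1[C@@H](c2ccc(OCc3ccccc3)c(OC)c2)C1(C(=O)OC)C(=O)OC | intermediate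
7 | methyl (1S,5R,6S)-6-[4-(benzyloxy)-3-methoxyphenyl]-2-oxo-3-oxabicyclo[3.1.0]hexane-1-carboxylate | O=C1OC[C@@H]2[C@@H](c3ccc(OCc4ccccc4)c(OC)c3)[C@]12C(=O)OC | intermediate
8 | formaldehyde (monomer from paraformaldehyde) | C=O | starting material
9 | methyl (3aR,4R,6aR)-4-[4-(benzyloxy)-3-methoxyphenyl]-1-oxotetrahydro-1H,3H-furo[3,4-c]furan-6a(6H)-carboxylate | O=C1OC[C@@H]2[C@H](c3ccc(OCc4ccccc4)c(OC)c3)OC[C@]12C(=O)OC | intermediate
10 | (3aR,4R,6aR)-4-[4-(benzyloxy)-3-methoxyphenyl]tetrahydro-1H,3H-furo[3,4-c]furan-1-one | O=C1OC[C@@H]2[C@H](c3ccc(OCc4ccccc4)c(OC)c3)OC[C@H]12 | intermediate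
11 | (3aR,4R,6aS)-4-[4-(benzyloxy)-3-methoxyphenyl]-6a-hydroxytetrahydro-1H,3H-furo[3,4-c]furan-1-one | O=C1OC[C@@H]2[C@H](c3ccc(OCc4ccccc4)c(OC)c3)OC[C@]12O | intermediate
12 | 1-(benzyloxy)-4-bromo-2-methoxybenzene | COc1cc(Br)ccc1OCc1ccccc1 | starting material
13 | [4-(benzyloxy)-3-methoxyphenyl]lithium (formed in the flask) | [Li]c1ccc(OCc2ccccc2)c(OC)c1 | intermediate
14 | [4-(benzyloxy)-3-methoxyphenyl]{(3S,4R,5R)-5-[4-(benzyloxy)-3-methoxyphenyl]-3-hydroxy-4-(hydroxymethyl)oxolan-3-yl}methanone (formed in the flask, in equilibrium with its cyclic hemiketal) | O=C(c1ccc(OCc2ccccc2)c(OC)c1)[C@@]1(O)CO[C@@H](c2ccc(OCc3ccccc3)c(OC)c2)[C@H]1CO | intermediate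
15 | (3S,4R,5R)-5-[4-(benzyloxy)-3-methoxyphenyl]-3-{[4-(benzyloxy)-3-methoxyphenyl](hydroxy)methyl}-4-(hydroxymethyl)oxolan-3-ol, both C7 epimers | OC(c1ccc(OCc2ccccc2)c(OC)c1)[C@@]1(O)CO[C@@H](c2ccc(OCc3ccccc3)c(OC)c2)[C@H]1CO | intermediate
16 | (1R,3aS,4R,6aR)-1,4-bis[4-(benzyloxy)-3-methoxyphenyl]tetrahydro-1H,3H-furo[3,4-c]furan-3a(4H)-ol | COc1cc([C@H]2OC[C@@H]3[C@H](c4ccc(OCc5ccccc5)c(OC)c4)OC[C@]23O)ccc1OCc1ccccc1 | intermediate
17 | (1R,3aS,4R,6aR)-1,4-bis(4-hydroxy-3-methoxyphenyl)tetrahydro-1H,3H-furo[3,4-c]furan-3a(4H)-ol | COc1cc([C@H]2OC[C@@H]3[C@H](c4ccc(O)c(OC)c4)OC[C@]23O)ccc1O | target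

**Step count.** Total: 9 steps. Longest linear sequence: 9 steps (1 to 17); 12 enters in step 7.

**Steps most likely to fail**

1. Step 4. Capture of the activated cyclopropane by the weakly nucleophilic formaldehyde oxygen may be outrun by ionisation to a free benzylic cation, which would lose the inversion that sets C7'. The Lewis acid may also oligomerise formaldehyde or hydroxymethylate the electron-rich arene. Fallback, from 7 back to 10: the two bonds are made one after the other. Ring opening of 7 with methanol (Sc(OTf)3 cat., CH2Cl2, 0 °C; SN2 with inversion at C7', a far better nucleophile than formaldehyde) should give methyl (4R)-4-{(R)-[4-(benzyloxy)-3-methoxyphenyl](methoxy)methyl}-2-oxooxolane-3-carboxylate F1. Krapcho dealkoxycarbonylation (LiCl, wet DMSO, 130 °C) then gives the lactone methyl ether F2. Trifluoroacetylation (LiN(SiMe3)2, CF3CO2CH2CF3, THF, −78 °C) gives the trifluoroacetyl lactone F3, which is not isolated, and diazo transfer with MsN3 and Et3N gives the diazo lactone F4. Rh2(OAc)4-catalysed 1,5 C–H insertion of the carbenoid into the O-methyl group (CH2Cl2, reflux) forms C9–C8 and delivers 10, cis-fused by necessity.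

2. Step 8. After ionisation at C7 a 1,2-shift from the neighbouring carbinol carbon C8 (pinacol-type rearrangement) may compete with ring closure. The acid may also reversibly open ring B at C7' and erode the endo configuration. Fallback, from 15 back to 16: ring A is closed at the primary carbon under base, with no cation. The (7R)-epimer of 15, F6, is separated (the other C7 epimer is returned to 14 by MnO2 oxidation and reduced again). Selective sulfonylation of the primary alcohol (TsCl, pyridine, 0 °C) gives the monotosylate F7, and NaH in THF should close ring A by Williamson displacement at C9' with C7 untouched, giving 16.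

3. Step 7. Addition of the aryllithium to the hindered carbonyl flanked by the lithium alkoxide may stall, or the opened keto alkoxide may take up a second aryl group. Fallback, from 11 back to 15: the order of reduction and arylation is reversed. Reduction of 11 with iBu2AlH (CH2Cl2, −78 °C) should give the lactol F5, and excess aryllithium 13 (THF, −78 to 0 °C) should add to its open hydroxy aldehyde form to give 15.

**Further compounds**

F1 | step 4 | methyl (4R)-4-{(R)-[4-(benzyloxy)-3-methoxyphenyl](methoxy)methyl}-2-oxooxolane-3-carboxylate (C3 epimers) | COC(=O)C1C(=O)OC[C@@H]1[C@@H](OC)c1ccc(OCc2ccccc2)c(OC)c1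
F2 | step 4 | (4R)-4-{(R)-[4-(benzyloxy)-3-methoxyphenyl](methoxy)methyl}oxolan-2-one | O=C1OC[C@@H](C1)[C@@H](OC)c1ccc(OCc2ccccc2)c(OC)c1
F3 | step 4 | (4R)-4-{(R)-[4-(benzyloxy)-3-methoxyphenyl](methoxy)methyl}-3-(trifluoroacetyl)oxolan-2-one | O=C(C1C(=O)OC[C@@H]1[C@@H](OC)c1ccc(OCc2ccccc2)c(OC)c1)C(F)(F)F
F4 | step 4 | (4R)-4-{(R)-[4-(benzyloxy)-3-methoxyphenyl](methoxy)methyl}-3-diazooxolan-2-one | [N-]=[N+]=C1C(=O)OC[C@@H]1[C@@H](OC)c1ccc(OCc2ccccc2)c(OC)c1
F5 | step 7 | (3aR,4R,6aS)-4-[4-(benzyloxy)-3-methoxyphenyl]tetrahydro-1H,3H-furo[3,4-c]furan-1,6a-diol (lactol, both anomers) | OC1OC[C@@H]2[C@H](c3ccc(OCc4ccccc4)c(OC)c3)OC[C@]12O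
F6 | step 8 | (3S,4R,5R)-5-[4-(benzyloxy)-3-methoxyphenyl]-3-{(R)-[4-(benzyloxy)-3-methoxyphenyl](hydroxy)methyl}-4-(hydroxymethyl)oxolan-3-ol | O[C@H](c1ccc(OCc2ccccc2)c(OC)c1)[C@@]1(O)CO[C@@H](c2ccc(OCc3ccccc3)c(OC)c2)[C@H]1CO
F7 | step 8 | primary mono-p-toluenesulfonate of F6 | O[C@H](c1ccc(OCc2ccccc2)c(OC)c1)[C@@]1(O)CO[C@@H](c2ccc(OCc3ccccc3)c(OC)c2)[C@H]1COS(=O)(=O)c1ccc(C)cc1
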